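## Retrosynthetic overview

1. The target is disconnected to an all-cis triene alcohol in which C1 carries the ester, C2 the free OH and C6 the side chain. Both oxiranes (ring C3–C4 and side-chain C10–C11) are formed last, in one flask without intermediate work-up: vanadium/t-BuOOH epoxidation directed by the C2 hydroxyl, then Shi epoxidation of the prenyl alkene.
2. The triene alcohol comes from a cis α′-acyloxy enone by Luche reduction. That enone comes from the trans α′-hydroxy enone and (R)-2-methylbutanoic acid by Mitsunobu inversion, and the hydroxy enone from enolate hydroxylation.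
3. The side chain is built by angeloylation (Yamaguchi), cross-metathesis with 2-methyl-2-butene (prenyl group) and Brown allylboration (sets C8) of the enal obtained by SeO2 oxidation of (R)-carvone 1.
4. Ring order: the carbocycle is bought as (R)-carvone (it fixes C6); the ring oxirane and the side-chain oxirane are closed in the same final operation.

Assumption: bisabolane locants are used throughout. Ring C1–C6: C1 bears the 2-methylbutanoate, C2 the OH, C3 the methyl, C6 the side chain. Side chain: C7(=C14H2)–C8(O-angeloyl)–C9H2–C10–C11. In these locants the target is (1R,2R,3R,4S,6S,8S,10R) with a (2R)-2-methylbutanoate and a (Z)-angelate; all four ring substituents (side chain, ester, OH, oxirane oxygen) are cis.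

## Route

Step 1
Reactants: 1 (R)-(−)-carvone
Product: 3 2-[(1R)-4-methyl-5-oxocyclohex-3-en-1-yl]prop-2-enal, via allylic alcohol 2 (not isolated)
Conditions: SeO2 (1.2 equiv), 1,4-dioxane, 80 °C
Reagents that add atoms: selenium dioxide, O=[Se]=O
Why: Riley-type allylic oxidation (ene reaction of SeO2, then 2,3-sigmatropic shift) takes place at the methyl group of the electron-rich 1,1-disubstituted isopropenyl alkene while the ring alkene is deactivated as an enone, and the primary allylic alcohol 2 is oxidised on to the enal by further SeO2; no stereocentre is formed and C6 is untouched.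

Step 2
Reactants: 3 2-[(1R)-4-methyl-5-oxocyclohex-3-en-1-yl]prop-2-enal
Product: 5 (5R)-5-[(3S)-3-hydroxyhexa-1,5-dien-2-yl]-2-methylcyclohex-2-en-1-one, via borinate ester 4 (not isolated)
Conditions: (−)-Ipc2BOMe, CH2=CHCH2MgBr, Et2O, 0 °C to rt; then 3, −78 °C; HOCH2CH2NH2 work-up
Reagents that add atoms: B-allyldiisopinocampheylborane of the (+)-α-pinene series, C=CCB([C@@H]1C[C@@H]2C[C@H]([C@H]1C)C2(C)C)[C@@H]1C[C@@H]2C[C@H]([C@H]1C)C2(C)C, made in the flask from allylmagnesium bromide, C=CC[Mg]Br
Why: Brown asymmetric allylboration through a closed six-membered chair transition state, in which the isopinocampheyl groups derived from (+)-α-pinene deliver the allyl group to the Si face of the aldehyde and so set C8 as S under reagent control, while the far less electrophilic enone ketone does not react at −78 °C and the amine work-up avoids alkaline peroxide that would epoxidise the enone.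

Step 3
Reactants: 5 (5R)-5-[(3S)-3-hydroxyhexa-1,5-dien-2-yl]-2-methylcyclohex-2-en-1-one
Product: 6 (5R)-5-[(3S)-3-hydroxy-6-methylhepta-1,5-dien-2-yl]-2-methylcyclohex-2-en-1-one
Conditions: second-generation Grubbs catalyst RuCl2(=CHPh)(PCy3)(H2IMes) (5 mol%), 2-methyl-2-butene (large excess), CH2Cl2, 40 °C
Reagents that add atoms: 2-methyl-2-butene, CC=C(C)C
Why: Olefin cross-metathesis in which only the monosubstituted vinyl group engages the ruthenium carbene (the 1,1-disubstituted C7=C14 and the trisubstituted enone alkene are too hindered or electron-poor), and the excess of 2-methyl-2-butene caps it as the trisubstituted prenyl alkene with loss of propene; no stereocentre is affected.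

Step 4
Reactants: 6 (5R)-5-[(3S)-3-hydroxy-6-methylhepta-1,5-dien-2-yl]-2-methylcyclohex-2-en-1-one; 7 angelic acid [(2Z)-2-methylbut-2-enoic acid]
Product: 8 (3S)-6-methyl-2-[(1R)-4-methyl-5-oxocyclohex-3-en-1-yl]hepta-1,5-dien-3-yl (2Z)-2-methylbut-2-enoate
Conditions: 7, 2,4,6-Cl3C6H2COCl, Et3N, toluene, rt; then 6, 75 °C
Reagents that add atoms: none
Why: Yamaguchi esterification, in which the alcohol attacks the angeloyl carbonyl of the mixed anhydride because the aroyl carbonyl is shielded by two ortho chlorines, and which is run without a nucleophilic catalyst so that the Z-alkene of the angelate does not isomerise to the tiglate; acylation on oxygen leaves C8 unchanged.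

Step 5
Reactants: 8 (3S)-6-methyl-2-[(1R)-4-methyl-5-oxocyclohex-3-en-1-yl]hepta-1,5-dien-3-yl (2Z)-2-methylbut-2-enoate
Product: 10 (3S)-2-[(1S,6S)-6-hydroxy-4-methyl-5-oxocyclohex-3-en-1-yl]-6-methylhepta-1,5-dien-3-yl (2Z)-2-methylbut-2-enoate, via sodium dienolate 9 (not isolated)
Conditions: NaN(SiMe3)2 (1.05 equiv), THF, −78 °C; then 2-(phenylsulfonyl)-3-phenyloxaziridine, −78 °C; aq NH4Cl
Reagents that add atoms: 2-(phenylsulfonyl)-3-phenyloxaziridine (Davis reagent), O=S(=O)(N1OC1c1ccccc1)c1ccccc1
Why: Kinetic deprotonation at the α′ carbon C1 gives the cross-conjugated sodium dienolate (the angelate has no α-hydrogen), and Davis oxidation transfers oxygen from the N-sulfonyloxaziridine to C1 on the face anti to the bulky C6 substituent, giving the 1,6-trans α′-hydroxy enone (1S) without touching the alkenes.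

Step 6
Reactants: 10 (3S)-2-[(1S,6S)-6-hydroxy-4-methyl-5-oxocyclohex-3-en-1-yl]-6-methylhepta-1,5-dien-3-yl (2Z)-2-methylbut-2-enoate; 11 (R)-2-methylbutanoic acid
Product: 12 (3S)-6-methyl-2-[(1S,6R)-4-methyl-6-{[(2R)-2-methylbutanoyl]oxy}-5-oxocyclohex-3-en-1-yl]hepta-1,5-dien-3-yl (2Z)-2-methylbut-2-enoate
Conditions: PPh3, DIAD, THF, 0 °C to rt
Reagents that add atoms: none
Why: Mitsunobu reaction, in which the carboxylate displaces the alkoxyphosphonium group at the carbonyl-activated C1 in an SN2 step with inversion, so that the (R)-2-methylbutanoate arrives cis to the C6 side chain (1R) while its own stereocentre, which is not involved, is kept.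

Step 7
Reactants: 12 (3S)-6-methyl-2-[(1S,6R)-4-methyl-6-{[(2R)-2-methylbutanoyl]oxy}-5-oxocyclohex-3-en-1-yl]hepta-1,5-dien-3-yl (2Z)-2-methylbut-2-enoate
Product: 13 (3S)-2-[(1S,5S,6R)-5-hydroxy-4-methyl-6-{[(2R)-2-methylbutanoyl]oxy}cyclohex-3-en-1-yl]-6-methylhepta-1,5-dien-3-yl (2Z)-2-methylbut-2-enoate
Conditions: NaBH4, CeCl3·7H2O, MeOH, −78 °C
Reagents that add atoms: none
Why: Luche 1,2-reduction, in which the hard cerium-modified borohydride attacks the enone carbonyl axially from the β face, anti to the axial C1 acyloxy group and as in the reduction of carvone to cis-carveol, to give the equatorial C2 alcohol cis to both the C1 oxygen and the C6 side chain, while the two esters and all alkenes survive and the low temperature suppresses 1,2-acyl migration.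

Step 8
Reactants: 13 (3S)-2-[(1S,5S,6R)-5-hydroxy-4-methyl-6-{[(2R)-2-methylbutanoyl]oxy}cyclohex-3-en-1-yl]-6-methylhepta-1,5-dien-3-yl (2Z)-2-methylbut-2-enoate
Product: 15 (1R,2R,3R,4S,6S,8S,10R)-8-angeloyloxy-3,4:10,11-diepoxy-1-[(2R)-2-methylbutanoyloxy]bisabol-7(14)-en-2-ol (target), via ring monoepoxide 14 (not isolated)
Conditions: VO(acac)2 (5 mol%), t-BuOOH (1.3 equiv), CH2Cl2, 0 °C to rt; solvent exchanged without work-up; then D-fructose-derived Shi ketone (catalyst, 1 equiv), Oxone (2KHSO5·KHSO4·K2SO4), NaHCO3, Bu4NHSO4, MeCN–CH2(OMe)2/aq disodium edetate Na2C10H14N2O8, pH 8, 0 °C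
Reagents that add atoms: tert-butyl hydroperoxide, CC(C)(C)OO; potassium peroxymonosulfate (KHSO5), [K+].[O-]S(=O)(=O)OO
Why: Hydroxyl-directed Sharpless-type vanadium epoxidation followed in the same flask by Shi asymmetric epoxidation: the C2 alkoxide binds pentavalent vanadium and the peroxide oxygen is delivered only to the syn (α) face of C3=C4 (3R,4S) against the steric bias, the alkenes without a free hydroxyl being inert to this catalyst, and the dioxirane from the D-fructose-derived ketone then attacks the electron-rich trisubstituted prenyl alkene through the spiro transition state on the face that gives 10R (the sense known for trans-disubstituted and trisubstituted alkenes), while the 1,1-disubstituted C7=C14 alkene (deactivated by the allylic ester) and the electron-poor angelate alkene react far more slowly and the near-neutral pH protects the vicinal hydroxy ester from acyl migration.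

## Compound list

1 | (R)-(−)-carvone [(5R)-2-methyl-5-(prop-1-en-2-yl)cyclohex-2-en-1-one] | C=C(C)[C@@H]1CC=C(C)C(=O)C1 | starting material
2 | (5R)-5-(3-hydroxyprop-1-en-2-yl)-2-methylcyclohex-2-en-1-one (allylic alcohol) | C=C(CO)[C@@H]1CC=C(C)C(=O)C1 | intermediate (not isolated)
3 | 2-[(1R)-4-methyl-5-oxocyclohex-3-en-1-yl]prop-2-enal | C=C(C=O)[C@@H]1CC=C(C)C(=O)C1 | intermediate
4 | O-diisopinocampheylboryl ether (borinate ester) of 5 | C=C([C@H](CC=C)OB([C@@H]1C[C@@H]2C[C@H]([C@H]1C)C2(C)C)[C@@H]1C[C@@H]2C[C@H]([C@H]1C)C2(C)C)[C@@H]1CC=C(C)C(=O)C1 | intermediate (not isolated)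
5 | (5R)-5-[(3S)-3-hydroxyhexa-1,5-dien-2-yl]-2-methylcyclohex-2-en-1-one | C=C([C@H](CC=C)O)[C@@H]1CC=C(C)C(=O)C1 | intermediate
6 | (5R)-5-[(3S)-3-hydroxy-6-methylhepta-1,5-dien-2-yl]-2-methylcyclohex-2-en-1-one | C=C([C@H](CC=C(C)C)O)[C@@H]1CC=C(C)C(=O)C1 | intermediate
7 | angelic acid [(2Z)-2-methylbut-2-enoic acid] | C/C=C(/C)C(=O)O | starting material
8 | (3S)-6-methyl-2-[(1R)-4-methyl-5-oxocyclohex-3-en-1-yl]hepta-1,5-dien-3-yl (2Z)-2-methylbut-2-enoate | C=C([C@H](CC=C(C)C)OC(=O)/C(C)=C\C)[C@@H]1CC=C(C)C(=O)C1 | intermediate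
9 | sodium cross-conjugated dienolate of 8 (C1=C2–O−) | C=C([C@H](CC=C(C)C)OC(=O)/C(C)=C\C)[C@@H]1CC=C(C)C([O-])=C1.[Na+] | intermediate (not isolated)
10 | (3S)-2-[(1S,6S)-6-hydroxy-4-methyl-5-oxocyclohex-3-en-1-yl]-6-methylhepta-1,5-dien-3-yl (2Z)-2-methylbut-2-enoate (OH trans to side chain) | C=C([C@H](CC=C(C)C)OC(=O)/C(C)=C\C)[C@@H]1CC=C(C)C(=O)[C@H]1O | intermediate
11 | (R)-2-methylbutanoic acid | CC[C@@H](C)C(=O)O | starting material
12 | (3S)-6-methyl-2-[(1S,6R)-4-methyl-6-{[(2R)-2-methylbutanoyl]oxy}-5-oxocyclohex-3-en-1-yl]hepta-1,5-dien-3-yl (2Z)-2-methylbut-2-enoate (ester cis to side chain) | C=C([C@H](CC=C(C)C)OC(=O)/C(C)=C\C)[C@@H]1CC=C(C)C(=O)[C@@H]1OC(=O)[C@H](C)CC | intermediate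
13 | (3S)-2-[(1S,5S,6R)-5-hydroxy-4-methyl-6-{[(2R)-2-methylbutanoyl]oxy}cyclohex-3-en-1-yl]-6-methylhepta-1,5-dien-3-yl (2Z)-2-methylbut-2-enoate (all-cis) | C=C([C@H](CC=C(C)C)OC(=O)/C(C)=C\C)[C@@H]1CC=C(C)[C@H](O)[C@@H]1OC(=O)[C@H](C)CC | intermediate
14 | (1R,2R,3R,4S,6S,8S)-8-angeloyloxy-3,4-epoxy-1-[(2R)-2-methylbutanoyloxy]bisabola-7(14),10-dien-2-ol (ring monoepoxide) | C=C([C@H](CC=C(C)C)OC(=O)/C(C)=C\C)[C@@H]1C[C@@H]2O[C@]2(C)[C@H](O)[C@@H]1OC(=O)[C@H](C)CC | intermediate (not isolated)
15 | (1R,2R,3R,4S,6S,8S,10R)-8-angeloyloxy-3,4:10,11-diepoxy-1-[(2R)-2-methylbutanoyloxy]bisabol-7(14)-en-2-ol | C=C([C@H](C[C@H]1OC1(C)C)OC(=O)/C(C)=C\C)[C@@H]1C[C@@H]2O[C@]2(C)[C@H](O)[C@@H]1OC(=O)[C@H](C)CC | target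

## Step count and risks

Total steps: 8. Longest linear sequence: 8 steps, from (R)-carvone 1; acids 7 and 11 are bought.

The three steps most likely to fail:

Step 8 (one-flask double epoxidation). The directed epoxidation must beat the steric bias of the all-cis α face, where the C1 ester is axial, and vanadium may instead oxidise the allylic alcohol back to enone 12. The Shi stage then exposes a vicinal hydroxy ester to aqueous buffer, where the ester can migrate from O1 to O2. The fallback sets out from 12 and makes the two oxiranes in separate operations, with the Shi reaction run before any free hydroxyl exists. Shi epoxidation of 12 under the standard conditions (ketone 30 mol%, Oxone 2KHSO5·KHSO4·K2SO4, K2CO3, pH 10.5, MeCN–CH2(OMe)2/water, 0 °C; the enone alkene is inert) gives the (10R)-epoxy enone F4. Luche reduction (NaBH4, CeCl3·7H2O, MeOH, −78 °C) gives the all-cis epoxy allylic alcohol F5. VO(acac)2/t-BuOOH in CH2Cl2 then closes the ring oxirane and comes back to the route at 15.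

Step 6 (Mitsunobu on an α-ketol). Elimination towards the dienone, or esterification with retention through an acyloxyphosphonium species, can compete. The fallback sets out from 10: Tf2O and pyridine in CH2Cl2 at −78 °C give the trans α′-triflate F3, which is displaced with inversion by cesium (R)-2-methylbutanoate (from 11 and Cs2CO3, 18-crown-6, toluene, 0 °C) and comes back to the route at 12.

Step 5 (enolate hydroxylation beside an ester). The free dienolate 9 may attack the angelate carbonyl through a six-membered transition state, and oxaziridine oxidations of enolates can stall at the sulfonimine adduct. The fallback sets out from 8 and avoids a free enolate. Soft enolisation (Me3SiOTf, Et3N, CH2Cl2, 0 °C) gives the cross-conjugated 2-(trimethylsilyloxy)-1,3-diene F1. Rubottom oxidation (mCPBA 1.0 equiv, NaHCO3, CH2Cl2–hexane, −78 °C, where the silyl enol ether reacts far faster than the prenyl alkene) gives, anti to the C6 substituent, the trans α′-(trimethylsilyloxy) ketone F2. Dilute HCl in THF removes the silyl group and comes back to the route at 10.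

Further compounds
F1 | step 5 | (3S)-6-methyl-2-[(1R)-4-methyl-5-(trimethylsilyloxy)cyclohexa-3,5-dien-1-yl]hepta-1,5-dien-3-yl (2Z)-2-methylbut-2-enoate | C=C([C@H](CC=C(C)C)OC(=O)/C(C)=C\C)[C@@H]1CC=C(C)C(O[Si](C)(C)C)=C1
F2 | step 5 | (3S)-6-methyl-2-[(1S,6S)-4-methyl-5-oxo-6-(trimethylsilyloxy)cyclohex-3-en-1-yl]hepta-1,5-dien-3-yl (2Z)-2-methylbut-2-enoate | C=C([C@H](CC=C(C)C)OC(=O)/C(C)=C\C)[C@@H]1CC=C(C)C(=O)[C@H]1O[Si](C)(C)C
F3 | step 6 | trifluoromethanesulfonate of 10 (OTf at C1 trans to the side chain) | C=C([C@H](CC=C(C)C)OC(=O)/C(C)=C\C)[C@@H]1CC=C(C)C(=O)[C@H]1OS(=O)(=O)C(F)(F)F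
F4 | step 8 | (10R)-10,11-epoxide of 12 (epoxy enone) | C=C([C@H](C[C@H]1OC1(C)C)OC(=O)/C(C)=C\C)[C@@H]1CC=C(C)C(=O)[C@@H]1OC(=O)[C@H](C)CC
F5 | step 8 | (10R)-10,11-epoxide of 13 (all-cis epoxy allylic alcohol) | C=C([C@H](C[C@H]1OC1(C)C)OC(=O)/C(C)=C\C)[C@@H]1CC=C(C)[C@H](O)[C@@H]1OC(=O)[C@H](C)CC
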